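**Assumption:** 2,2-dimethyl-2H-chromen-7-ol and methyl (R)-glycidate (the L-serine-derived enantiomer) are taken as catalogue compounds.

## Retrosynthetic overview

1. The target comes from its (2R,3R)-3-hydroxy analogue 13 by SmI2 removal of the C3–OH, which is a traceless stereo-relay carried on the C2–C3–C4 carbons of the glycidate.
2. Ring C is closed last: the C2–O1 bond forms by anodic dehydrogenative cyclisation of α-hydroxydihydrochalcone 11 through a B-ring o-quinone methide, and the L-serine-derived C3 carbinol sets C2 trans.
3. The C4–C4a bond comes from the aryllithium of bromophenol 7 adding to lactone 10. The free phenol of 7 becomes O1, so the prenyl group ends at C6 by symmetry.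
4. Lactone 10 comes from Friedel–Crafts opening of methyl (R)-glycidate by the intact chromenol 8.
5. Ring order: B-ring chromene (bought) → temporary lactone → A ring attached → pyranone ring C.

## Route

**Step 1**
Reactants: 1 phloroglucinol; 2 chloromethyl methyl ether (MOMCl)
Product: 3, 3,5-bis(methoxymethoxy)phenol
Conditions: MOMCl (2.0 equiv), i-Pr2NEt, CH2Cl2/DMF, 0 °C → rt; chromatography (mono- and tris-ethers recycled)
Reagents that add atoms: MOMCl, COCCl
Why: Statistical O-alkylation (MOM acetal formation) of a C3-symmetric triphenol leaves one oxygen, the future O1, free and distinct from the other two.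

**Step 2**
Reactants: 3; 4 prenyl bromide (1-bromo-3-methylbut-2-ene)
Product: 5, 3,5-bis(methoxymethoxy)-4-(3-methylbut-2-en-1-yl)phenol
Conditions: n-BuLi (2.3 equiv), TMEDA, THF, 0 °C → rt; CuBr·SMe2 (10 mol %), then 4, −78 → 0 °C
Reagents that add atoms: prenyl bromide, CC(C)=CCBr
Why: Directed ortho-metalation of the lithium phenoxide at the only C–H flanked by two MOM ethers, then copper-mediated SN2 allylation, puts a normal prenyl group para to the phenol and keeps the ring symmetric.

**Step 3**
Reactants: 5; 6 N-bromosuccinimide
Product: 7, 2-bromo-3,5-bis(methoxymethoxy)-4-(3-methylbut-2-en-1-yl)phenol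
Conditions: NBS (1.0 equiv), i-Pr2NH (10 mol %), CH2Cl2, −78 °C
Reagents that add atoms: NBS, O=C1CCC(=O)N1Br
Why: Amine-catalysed ortho-bromination of the phenol (electrophilic aromatic substitution) has only one kind of ring C–H to attack, and the low temperature spares the trisubstituted alkene.

**Step 4**
Reactants: 8 2,2-dimethyl-2H-chromen-7-ol; 9 methyl (R)-glycidate
Product: 10, (3R)-3-hydroxy-8,8-dimethyl-3,4-dihydro-2H,8H-pyrano[3,2-g]chromen-2-one
Conditions: Sc(OTf)3 (5 mol %), HFIP/CH2Cl2, 0 °C → rt; then PPTS (cat.), toluene, 50 °C (−MeOH)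
Reagents that add atoms: methyl (R)-glycidate, COC(=O)[C@H]1CO1
Why: Friedel–Crafts epoxide opening at the unsubstituted epoxide carbon by chromene C6 (para to the ring oxygen, ortho to OH; C8 is flanked on both sides) followed by lactonisation; the glycidate stereocenter is not a reacting centre, so its (R) configuration is carried over unchanged.

**Step 5**
Reactants: 7; 10
Product: 11, (2R)-2-hydroxy-1-[2-hydroxy-4,6-bis(methoxymethoxy)-5-(3-methylbut-2-en-1-yl)phenyl]-3-(7-hydroxy-2,2-dimethyl-2H-chromen-6-yl)propan-1-one
Conditions: 7, NaH (1.05 equiv), THF, 0 °C; t-BuLi (2.0 equiv), −78 °C; add 10 (pre-treated with LiHMDS, 1.0 equiv), −78 → −30 °C; aq NH4Cl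
Reagents that add atoms: none
Why: Br/Li exchange on the phenoxide and acyl substitution on the aryl lactone (phenoxide leaving group) give the ketone, with the α-alkoxide and the di-ortho-substituted aryl ketone preventing enolisation and over-addition; the free phenol ortho to the ketone is the one remote from the prenyl group.

**Step 6**
Reactants: 11
Product: 12, (2R,3R)-3-hydroxy-2-(7-hydroxy-2,2-dimethyl-2H-chromen-6-yl)-5,7-bis(methoxymethoxy)-6-(3-methylbut-2-en-1-yl)-2,3-dihydro-4H-chromen-4-one
Conditions: undivided cell, graphite anode | Pt cathode, constant current (2.2 F mol⁻¹), n-Bu4NPF6 (0.1 M), 2,6-lutidine (2 equiv), CH2Cl2/HFIP 9:1, 0 °C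
Reagents that add atoms: none
Why: Proposed new method: anodic two-electron/two-proton oxidation of the most electron-rich ring (the B-ring o-alkylphenol) should give an o-quinone methide at C2 that the A-ring phenol captures in a 6-membered closure; the C3 carbinol sits pseudo-equatorial in a chair-like transition state so the aryl group ends trans (2R), and because closure is reversible through the same o-quinone methide the trans isomer is also the thermodynamic product; the closest known reactions are DDQ/Ag2O oxidative cyclisations of 2′-hydroxydihydrochalcones and anodic benzylic C–H etherification.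

**Step 7**
Reactants: 12
Product: 13, (2R,3R)-3,5,7-trihydroxy-2-(7-hydroxy-2,2-dimethyl-2H-chromen-6-yl)-6-(3-methylbut-2-en-1-yl)-2,3-dihydro-4H-chromen-4-one
Conditions: 2 M HCl, MeOH/THF, 40 °C
Reagents that add atoms: none
Why: Acidic hydrolysis of the two MOM acetals is done while the C3–OH is still present, so any acid-induced opening and reclosure at C2 returns to the favoured trans isomer and the configuration is not lost.

**Step 8**
Reactants: 13
Product: 14, (2S)-5,7-dihydroxy-2-(7-hydroxy-2,2-dimethyl-2H-chromen-6-yl)-6-(3-methylbut-2-en-1-yl)-2,3-dihydro-4H-chromen-4-one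
Conditions: SmI2 (3 equiv), degassed THF/MeOH 10:1, −78 °C, 20 min; aq NH4Cl
Reagents that add atoms: none
Why: SmI2 reductive cleavage of the α-hydroxy ketone (ketyl, loss of hydroxide, protonation of the samarium enolate by MeOH) removes the C3–OH without touching C2; the descriptor changes from 2R to 2S only because the CIP priorities change.

## Compound list

1 | phloroglucinol | Oc1cc(O)cc(O)c1 | starting material
2 | chloromethyl methyl ether | COCCl | starting material
3 | 3,5-bis(methoxymethoxy)phenol | COCOc1cc(O)cc(OCOC)c1 | intermediate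
4 | prenyl bromide | CC(C)=CCBr | starting material
5 | 3,5-bis(methoxymethoxy)-4-(3-methylbut-2-en-1-yl)phenol | COCOc1cc(O)cc(OCOC)c1CC=C(C)C | intermediate
6 | N-bromosuccinimide | O=C1CCC(=O)N1Br | starting material
7 | 2-bromo-3,5-bis(methoxymethoxy)-4-(3-methylbut-2-en-1-yl)phenol | COCOc1cc(O)c(Br)c(OCOC)c1CC=C(C)C | intermediate
8 | 2,2-dimethyl-2H-chromen-7-ol | CC1(C)C=Cc2ccc(O)cc2O1 | starting material
9 | methyl (R)-glycidate (methyl (2R)-oxirane-2-carboxylate) | COC(=O)[C@H]1CO1 | starting material (chiral)
10 | (3R)-3-hydroxy-8,8-dimethyl-3,4-dihydro-2H,8H-pyrano[3,2-g]chromen-2-one | CC1(C)C=Cc2cc3C[C@@H](O)C(=O)Oc3cc2O1 | intermediate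
11 | (2R)-2-hydroxy-1-[2-hydroxy-4,6-bis(methoxymethoxy)-5-prenylphenyl]-3-(7-hydroxy-2,2-dimethyl-2H-chromen-6-yl)propan-1-one | COCOc1cc(O)c(C(=O)[C@H](O)Cc2cc3C=CC(C)(C)Oc3cc2O)c(OCOC)c1CC=C(C)C | intermediate
12 | (2R,3R)-3-hydroxy-2-(7-hydroxy-2,2-dimethyl-2H-chromen-6-yl)-5,7-bis(methoxymethoxy)-6-prenylchroman-4-one | CC(C)=CCc1c(OCOC)cc2c(c1OCOC)C(=O)[C@H](O)[C@@H](c1cc3c(cc1O)OC(C)(C)C=C3)O2 | intermediate
13 | (2R,3R)-3,5,7-trihydroxy-2-(7-hydroxy-2,2-dimethyl-2H-chromen-6-yl)-6-prenylchroman-4-one | CC(C)=CCc1c(O)cc2c(c1O)C(=O)[C@H](O)[C@@H](c1cc3c(cc1O)OC(C)(C)C=C3)O2 | intermediate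
14 | (2S)-5,7-dihydroxy-2-(7-hydroxy-2,2-dimethyl-2H-chromen-6-yl)-6-(3-methylbut-2-en-1-yl)-2,3-dihydro-4H-chromen-4-one | CC(C)=CCc1c(O)cc2c(c1O)C(=O)C[C@@H](c1cc3c(cc1O)OC(C)(C)C=C3)O2 | target

## Summary

Total step count: 8. Longest linear sequence: 7 (steps 1, 2, 3, 5, 6, 7, 8).

Three steps most likely to fail:

- **Step 6 (proposed new anodic cyclisation).** Risks are phenoxyl or chromene dimerisation, tautomerisation of the o-quinone methide that would erode C3, and over-oxidation to the flavonol. Fallback (known chemistry): protect C3–OH as the TBS ether and close the ring with stoichiometric DDQ (or Ag2O), the established hydride-abstraction oxidative cyclisation of 2′-hydroxydihydrochalcones, then remove the silyl group.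
- **Step 8 (SmI2 on the unprotected ketol).** Risks are ring opening of the samarium enolate to the chalcone (loss of ee) and over-reduction of the ketone. Fallback: silylate the three phenols (TBSCl), convert C3–OH to the imidazolyl thiocarbonate, run a Barton–McCombie radical deoxygenation ((TMS)3SiH, AIBN), which avoids any enolate, then desilylate with buffered HF·pyridine.
- **Step 4 (Friedel–Crafts opening of the glycidate).** Risks are acid-induced dimerisation of the chromene and O-alkylation. Fallback: switch to an aryl-metal nucleophile, using CuI-catalysed opening of 9 with the Grignard reagent of 6-bromo-7-(methoxymethoxy)-2,2-dimethyl-2H-chromene (THF, −30 °C), then acidic MOM removal and lactonisation to 10.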